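I watched the partner.

the same everywhere: starting material 0.16 M; radical scavenger 0.5 mol%
- birch: partner 1 equiv (fed, over 50 min); initiator 0.5 mol%; run made earlier
- larch: partner 1 equiv (fed, over 50 min); initiator 0.75 mol%; run made earlier
- flask: partner 1.00 equiv (fed, over 50 min); initiator 1 mol%; time 4.0 d

| run | time / d | starting material / % | target / % | isomer of the product / % |
|---|---|---|---|---|
| birch | 0.500 | 45.0 | 40.8 | 14.9 |
| birch | 1.04 | 26.0 | 55.5 | 19.8 |
| birch | 1.67 | 24.1 | 53.5 | 20.1 |
| birch | 2.00 | 23.7 | 56.5 | 20.3 |
| birch | 2.50 | 24.1 | 57.8 | 17.8 |
| birch | 3.00 | 24.8 | 56.6 | 18.9 |
| larch | 0.500 | 26.9 | 52.9 | 20.1 |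
| larch | 1.04 | 16.1 | 61.9 | 24.1 |
| larch | 1.67 | 14.1 | 61.5 | 22.7 |
| larch | 2.00 | 15.2 | 60.2 | 22.7 |
| larch | 2.50 | 13.4 | 62.8 | 24.5 |
| larch | 3.00 | 15.4 | 62.8 | 24.0 |

(standard deviation of a reading: 1 percentage point)

- the reaction counts as stopped when no species that holds the starting material changes by six tenths of a point or more over the second half of the time

- the state of affairs at 4.0 d: stopped, and by what, or still going (it is still moving / the partner has run out first / forward and back rates have come level / all of the starting material has reacted)
- how much of the starting material has reacted by 4.0 d
- how much target there is at 4.0 d, in percent of the starting material charged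
- how much isomer of the product there is at 4.0 d, in percent of the starting material charged

Birch levelled off at 24.2% starting material, read as the mean from 1.67 d on. Larch, with 0.75 mol% of initiator against 0.5 mol% in birch, read the same way gave 14.5%, which is lower than birch. I reckoned between two extreme flasks. Suppose every partner molecule meets a chain: with 1.00 equiv charged, the starting material ends at zero. Suppose the radical scavenger takes every radical: nothing reacts. To place the real flasks, I counted two radicals per initiator and one taken per scavenger, so the radical excess is twice the initiator loading less the scavenger loading: 0.5 mol% in birch, 1 mol% in larch and 1.5 mol% in the new flask.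

I then replaced the falling chain rate by a mean proportional to that excess, set against a steady pseudo-first-order loss of partner, the limiting reagent; that loss was my inference. Partner lost over partner used then equals a fixed excess divided by the radical excess. Birch gave 0.16 mol% for this fixed excess and larch 0.17 mol%, a ratio of 1.06, which was my check on using a mean. I took 0.16 mol%, the break-even excess: the radical excess at which as much partner is lost as used. The new flask's remainder is this excess over itself plus the radical excess, 9.89%, so my conversion was 90.1%.

The forecast said the partner has run out first, with 89.5% reacted (from 87% to 92.5%), 65.2% target and 24.5% isomer of the product, holding that “faster reaction wastes less”.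

At 4.0 d the flask stood thus: the partner has run out first, with 0.014% of the partner left, 88.9% reacted, 64.5% target and 23.9% isomer of the product.

    2 chain carrier → ended chains B (k = 2.00 × 10⁸ M⁻¹ s⁻¹)
    partner → decomposed reagent (k = 0.0220 h⁻¹)
    starting material + initiating radical → chain carrier (k = 3.40 × 10⁷ M⁻¹ h⁻¹)
    initiator → 2 initiating radical (k = 0.140 h⁻¹)
    target ⇌ isomer of the product (K = 0.370, k = 0.400 h⁻¹)
    2 initiating radical → ended chains A (k = 7.00 × 10⁸ M⁻¹ s⁻¹)
    partner + chain carrier → target + initiating radical (k = 12000 M⁻¹ s⁻¹)
    radical scavenger + initiating radical → ended chains C (k = 1.40 × 10⁷ M⁻¹ s⁻¹)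

Reckoned backwards, the flask's conversion gives a break-even excess of 0.19 mol%, against the 0.16 mol% I carried in. A neighbouring flask with 0.25 mol% of initiator had a radical excess of 0 mol%, so the same reckoning put its remaining starting material at 100%. That neighbour reached a conversion of 0.724%, and 12% of its partner was left at 4.00 d.

The earlier runs and the new flask are calculated with constants of no real substance; the scatter is artificial.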